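**Plan**
- Feature: in ring C, C3 (bearing OMe) and C4 (the carbonyl carbon) are adjacent oxygenated carbons, the methyl enol ether of a chromane-3,4-dione. One oxidation level lower this is an α-ketol, so C3–C4 is an acyloin bond between two formyl carbons.
- Retrosynthesis: the 5-OH is traced to its methyl ether and the O3–CH3 bond is cut (flavonol, then ketol). C3–C4 is cut to a dialdehyde, the O1–C2 ether bond to a salicylaldehyde plus an α-bromo arylacetate, and the formyl C–C bond to ring A last.
- Forward: ring A is bought, formylated and mono-demethylated; ring B arrives with the arylacetate by O-alkylation (O1–C2); redox adjustment gives the dialdehyde; ring C closes last by a carbene-catalysed benzoin (C3–C4); oxidation, 3-O-methylation and 5-O-demethylation finish.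
- Stereochemistry: the target is achiral. C2 and C3 exist only in racemic intermediates, are expected trans in the ketol by equilibration, and both vanish on oxidation to the flavonol.

Key step: step 7

Remark: every stereogenic intermediate is carried as the racemate; the trans configuration written for ketol 11 is the expected equilibrium isomer and is not needed later.

Step 1
Reactants: 1 1,2,3,5-tetramethoxybenzene
Product: 3 2,3,4,6-tetramethoxybenzaldehyde, via aryl dimethyliminium chloride 2 (not isolated)
Conditions: POCl3, DMF, 0 → 70 °C; then H2O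
Reagents that add atoms: N,N-dimethylformamide CN(C)C=O (formyl carbon); water O (carbonyl oxygen)
Why: Vilsmeier–Haack formylation, in which the two free positions of 1 are equivalent and each is ortho, ortho and para to methoxy groups, so the chloroiminium ion should give one iminium salt that water hydrolyses to the aldehyde.

Step 2
Reactants: 3 2,3,4,6-tetramethoxybenzaldehyde
Product: 5 2-hydroxy-3,4,6-trimethoxybenzaldehyde, via aryloxydichloroborane chelate 4 (not isolated)
Conditions: BCl3 (1.1 equiv), CH2Cl2, −78 → 0 °C; then H2O
Reagents that add atoms: none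
Why: Chelation-directed Lewis acid cleavage of an aryl methyl ether ortho to a carbonyl group, where the C2 methoxy group is buttressed by the C3 methoxy group, twisted out of conjugation and therefore the more basic one, the same preference that gives 2-hydroxy-3,4,6-trimethoxyaryl ketones in acylative demethylations of 1.

Step 3
Reactants: 6 methyl 2-(2-methoxyphenyl)acetate
Product: 7 methyl 2-bromo-2-(2-methoxyphenyl)acetate (racemic)
Conditions: N-bromosuccinimide, azobisisobutyronitrile (cat.), PhCF3, 80 °C
Reagents that add atoms: N-bromosuccinimide O=C1CCC(=O)N1Br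
Why: Wohl–Ziegler radical bromination at a C–H that is both benzylic and α to the ester, with a non-polar solvent and a radical initiator to keep the reagent from brominating the anisole ring.

Step 4
Reactants: 5 2-hydroxy-3,4,6-trimethoxybenzaldehyde; 7 methyl 2-bromo-2-(2-methoxyphenyl)acetate
Product: 8 methyl 2-(2-formyl-3,5,6-trimethoxyphenoxy)-2-(2-methoxyphenyl)acetate (racemic)
Conditions: K2CO3, DMF, rt
Reagents that add atoms: none
Why: Williamson ether synthesis, in which the phenoxide of 5 displaces bromide from an SN2-activated benzylic α-bromo ester that has no β-hydrogen, while carbonate at room temperature is too weak to enolise the product ester towards an aldol with the neighbouring formyl group; the new stereocentre is racemic.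

Step 5
Reactants: 8 methyl 2-(2-formyl-3,5,6-trimethoxyphenoxy)-2-(2-methoxyphenyl)acetate
Product: 9 2-[2-(hydroxymethyl)-3,5,6-trimethoxyphenoxy]-2-(2-methoxyphenyl)ethan-1-ol (racemic)
Conditions: LiAlH4, THF, 0 °C; then H2O, aq NaOH
Reagents that add atoms: none
Why: Hydride reduction of the ester and the aldehyde in one operation, which removes the need to tell the two carbonyl groups apart, with a basic work-up that spares the acid-labile 2,4,6-trioxygenated benzyl alcohol.

Step 6
Reactants: 9 2-[2-(hydroxymethyl)-3,5,6-trimethoxyphenoxy]-2-(2-methoxyphenyl)ethan-1-ol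
Product: 10 3,4,6-trimethoxy-2-[1-(2-methoxyphenyl)-2-oxoethoxy]benzaldehyde (racemic), used crude at once
Conditions: Dess–Martin periodinane (2.5 equiv), pyridine, CH2Cl2, 0 °C → rt
Reagents that add atoms: none
Why: Dess–Martin oxidation of both primary alcohols under pyridine-buffered conditions, preferred to activated-DMSO methods because the electron-rich benzylic alcohol could ionise at the alkoxysulfonium stage and the α-aryl-α-aryloxy aldehyde is easily enolised by amine bases.

Step 7
Reactants: 10 3,4,6-trimethoxy-2-[1-(2-methoxyphenyl)-2-oxoethoxy]benzaldehyde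
Product: 11 trans-3-hydroxy-5,7,8-trimethoxy-2-(2-methoxyphenyl)chroman-4-one (racemic)
Conditions: 3-benzyl-5-(2-hydroxyethyl)-4-methylthiazolium chloride (20 mol%), Et3N (15 mol%), t-BuOH/THF 1:1, slow addition of 10 to 0.02 M, 40 °C, argon
Reagents that add atoms: none
Why: Proposed new method: the thiazol-2-ylidene freed by Et3N adds to the aromatic formyl group of 10, proton transfer gives the Breslow enaminol (an acyl anion equivalent at C4), and this carbon attacks the tethered aliphatic formyl carbon (C3) before the adduct releases the carbene and the C4 ketone. The closest known reaction type is the carbene-catalysed intramolecular crossed benzoin of 2-(2-oxoalkoxy)benzaldehydes, an aldehyde–ketone union that gives 3-hydroxychroman-4-ones, together with the carbene-catalysed cyclisation of aliphatic dialdehydes to cyclic acyloins; the aryl aldehyde–alkyl aldehyde pairing on an aryl ether tether is the untested part. Ring C closes in a 6-exo-trig mode, because the O1–C2 ether link made in step 4 lets C3 and C4 meet only in a six-membered ring. The selectivity needed is that the aromatic aldehyde is the donor and the aliphatic aldehyde only the acceptor, since an enaminol formed at the aliphatic carbon has the aryloxide on the neighbouring carbon and could expel it; the substrate should favour this because the aliphatic formyl group sits on a fully substituted, crowded carbon (slow carbene addition and deprotonation) yet is the more electrophilic acceptor, while the aryl adduct has the more acidic benzylic C–H. C2 is already stereogenic but labile and C3 is new; its configuration is under thermodynamic control, because C3 lies α to the ketone and should epimerise under the amine to the trans isomer with both substituents equatorial. Substoichiometric weak base, slow addition and dilution are meant to hold back the five-ring aldol of the enolisable aldehyde and intermolecular benzoin, and any cis or 4-hydroxy-3-one ketol would converge with 11 in step 8.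

Step 8
Reactants: 11 trans-3-hydroxy-5,7,8-trimethoxy-2-(2-methoxyphenyl)chroman-4-one
Product: 13 3-hydroxy-5,7,8-trimethoxy-2-(2-methoxyphenyl)-4H-chromen-4-one, via chromane-3,4-dione 12 (not isolated)
Conditions: Dess–Martin periodinane (1.2 equiv), pyridine, CH2Cl2, 0 °C → rt
Reagents that add atoms: none
Why: Dess–Martin oxidation of the secondary alcohol of an α-ketol to the 1,2-dione, which should tautomerise through its acidic C2–H to the aromatic 3-hydroxy-4-pyranone, so that both stereocentres disappear.

Step 9
Reactants: 13 3-hydroxy-5,7,8-trimethoxy-2-(2-methoxyphenyl)-4H-chromen-4-one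
Product: 14 3,5,7,8-tetramethoxy-2-(2-methoxyphenyl)-4H-chromen-4-one
Conditions: MeI, K2CO3, acetone, reflux
Reagents that add atoms: iodomethane CI
Why: Williamson O-methylation of the acidic enolic 3-hydroxyl, the only free hydroxyl in 13.

Step 10
Reactants: 14 3,5,7,8-tetramethoxy-2-(2-methoxyphenyl)-4H-chromen-4-one
Product: 16 5-hydroxy-3,7,8-trimethoxy-2-(2-methoxyphenyl)-4H-chromen-4-one, via 5-O-dichloroboron chelate 15 (not isolated)
Conditions: BCl3 (1.5 equiv), CH2Cl2, −78 → 0 °C; then H2O
Reagents that add atoms: none
Why: Chelation-controlled Lewis acid demethylation, in which BCl3 bound to the C4 carbonyl oxygen reaches the peri 5-methoxy group through a six-membered chelate that is favoured over the five-membered one to the 3-methoxy group, so the 5-methyl ether alone should be cleaved at low temperature.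

**Compound list**
1 | 1,2,3,5-tetramethoxybenzene | COc1cc(OC)c(OC)c(OC)c1 | starting material
2 | N,N-dimethyl-1-(2,3,4,6-tetramethoxyphenyl)methaniminium chloride | COc1cc(OC)c(OC)c(OC)c1C=[N+](C)C.[Cl-] | intermediate
3 | 2,3,4,6-tetramethoxybenzaldehyde | COc1cc(OC)c(OC)c(OC)c1C=O | intermediate
4 | 2-(dichloroboranyloxy)-3,4,6-trimethoxybenzaldehyde | COc1cc(OC)c(OC)c(OB(Cl)Cl)c1C=O | intermediate
5 | 2-hydroxy-3,4,6-trimethoxybenzaldehyde | COc1cc(OC)c(OC)c(O)c1C=O | intermediate
6 | methyl 2-(2-methoxyphenyl)acetate | COC(=O)Cc1ccccc1OC | starting material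
7 | methyl 2-bromo-2-(2-methoxyphenyl)acetate (racemic) | COC(=O)C(Br)c1ccccc1OC | intermediate
8 | methyl 2-(2-formyl-3,5,6-trimethoxyphenoxy)-2-(2-methoxyphenyl)acetate (racemic) | COC(=O)C(Oc1c(OC)c(OC)cc(OC)c1C=O)c1ccccc1OC | intermediate
9 | 2-[2-(hydroxymethyl)-3,5,6-trimethoxyphenoxy]-2-(2-methoxyphenyl)ethan-1-ol (racemic) | OCC(Oc1c(OC)c(OC)cc(OC)c1CO)c1ccccc1OC | intermediate
10 | 3,4,6-trimethoxy-2-[1-(2-methoxyphenyl)-2-oxoethoxy]benzaldehyde (racemic) | COc1ccccc1C(C=O)Oc1c(OC)c(OC)cc(OC)c1C=O | intermediate
11 | trans-3-hydroxy-5,7,8-trimethoxy-2-(2-methoxyphenyl)chroman-4-one (racemic; the 2R,3R enantiomer is drawn) | COc1ccccc1[C@H]1Oc2c(OC)c(OC)cc(OC)c2C(=O)[C@@H]1O | intermediate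
12 | 5,7,8-trimethoxy-2-(2-methoxyphenyl)chromane-3,4-dione (racemic) | COc1ccccc1C1Oc2c(OC)c(OC)cc(OC)c2C(=O)C1=O | intermediate
13 | 3-hydroxy-5,7,8-trimethoxy-2-(2-methoxyphenyl)-4H-chromen-4-one | COc1ccccc1-c1oc2c(OC)c(OC)cc(OC)c2c(=O)c1O | intermediate
14 | 3,5,7,8-tetramethoxy-2-(2-methoxyphenyl)-4H-chromen-4-one | COc1ccccc1-c1oc2c(OC)c(OC)cc(OC)c2c(=O)c1OC | intermediate
15 | 5-(dichloroboranyloxy)-3,7,8-trimethoxy-2-(2-methoxyphenyl)-4H-chromen-4-one | COc1ccccc1-c1oc2c(OC)c(OC)cc(OB(Cl)Cl)c2c(=O)c1OC | intermediate
16 | 5-hydroxy-3,7,8-trimethoxy-2-(2-methoxyphenyl)-4H-chromen-4-one (5-hydroxy-3,7,8,2'-tetramethoxyflavone) | COc1ccccc1-c1oc2c(OC)c(OC)cc(O)c2c(=O)c1OC | target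

**Step count**
Total steps: 10. Longest linear sequence: 9 steps, from 1 to 16 (steps 1, 2 and 4–10); the branch from 6 (step 3) joins at step 4.

**Steps most likely to fail**

1. Step 7. The carbene may engage the aliphatic formyl group instead of the aromatic one, and the enaminol formed there can lose the aryloxide by β-elimination (internal redox followed by acyl transfer). The enolisable aldehyde may also close a five-membered ring by base-mediated aldol addition before the benzoin takes place. The fallback uses known chemistry and builds ring C from the acetophenone side. From 1, Friedel–Crafts acetylation with AcCl and AlCl3 in Et2O, which also cleaves the crowded ortho methyl ether, should give 1-(2-hydroxy-3,4,6-trimethoxyphenyl)ethan-1-one F1. Claisen–Schmidt condensation with 2-methoxybenzaldehyde (KOH, EtOH) gives (E)-1-(2-hydroxy-3,4,6-trimethoxyphenyl)-3-(2-methoxyphenyl)prop-2-en-1-one F2. Oxidative cyclisation with catalytic iodine in DMSO at 120 °C gives 5,7,8-trimethoxy-2-(2-methoxyphenyl)-4H-chromen-4-one F3. Epoxidation of the C2–C3 double bond with dimethyldioxirane in acetone gives 2,3-epoxy-5,7,8-trimethoxy-2-(2-methoxyphenyl)chroman-4-one F4, which a trace of p-toluenesulfonic acid isomerises to flavonol 13. The route is rejoined there, before step 9.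

2. Step 6. The freshly formed α-aryl-α-aryloxy aldehyde may enolise and then undergo aldol closure or loss of the aryloxide. The electron-rich benzylic alcohol may ionise, and the half-oxidised hydroxy aldehyde may form a lactol that is over-oxidised. The fallback reaches the aldehyde oxidation level by reduction instead of oxidation. From 8, the aryl formyl group is masked with HC(OMe)3 in MeOH and catalytic pyridinium p-toluenesulfonate to give methyl 2-[2-(dimethoxymethyl)-3,5,6-trimethoxyphenoxy]-2-(2-methoxyphenyl)acetate F5. iBu2AlH in toluene at −78 °C should take the α-aryloxy ester only as far as 2-[2-(dimethoxymethyl)-3,5,6-trimethoxyphenoxy]-2-(2-methoxyphenyl)acetaldehyde F6. Brief treatment with dilute aqueous oxalic acid in THF removes the very labile acetal and returns to dialdehyde 10, which enters step 7.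

3. Step 10. Over-cleavage may occur, with loss of the 3-methyl ether through its five-membered chelate or of the 8-methyl ether alongside the 5-methyl ether. The fallback reverses the order of the last two operations. From 13, BCl3 (2.5 equiv) in CH2Cl2 cleaves the 5-methyl ether while the 3-hydroxyl is still free, giving 3,5-dihydroxy-7,8-dimethoxy-2-(2-methoxyphenyl)-4H-chromen-4-one F7. One equivalent of MeI with K2CO3 in acetone at room temperature then methylates the 3-hydroxyl in preference to the strongly chelated 5-hydroxyl and arrives at target 16.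

Further compounds
F1 | step 7 | 1-(2-hydroxy-3,4,6-trimethoxyphenyl)ethan-1-one | CC(=O)c1c(O)c(OC)c(OC)cc1OC
F2 | step 7 | (E)-1-(2-hydroxy-3,4,6-trimethoxyphenyl)-3-(2-methoxyphenyl)prop-2-en-1-one | COc1ccccc1/C=C/C(=O)c1c(O)c(OC)c(OC)cc1OC
F3 | step 7 | 5,7,8-trimethoxy-2-(2-methoxyphenyl)-4H-chromen-4-one | COc1ccccc1-c1cc(=O)c2c(OC)cc(OC)c(OC)c2o1
F4 | step 7 | 2,3-epoxy-5,7,8-trimethoxy-2-(2-methoxyphenyl)chroman-4-one (racemic) | COc1ccccc1C12OC1C(=O)c1c(OC)cc(OC)c(OC)c1O2
F5 | step 6 | methyl 2-[2-(dimethoxymethyl)-3,5,6-trimethoxyphenoxy]-2-(2-methoxyphenyl)acetate (racemic) | COC(=O)C(Oc1c(OC)c(OC)cc(OC)c1C(OC)OC)c1ccccc1OC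
F6 | step 6 | 2-[2-(dimethoxymethyl)-3,5,6-trimethoxyphenoxy]-2-(2-methoxyphenyl)acetaldehyde (racemic) | O=CC(Oc1c(OC)c(OC)cc(OC)c1C(OC)OC)c1ccccc1OC
F7 | step 10 | 3,5-dihydroxy-7,8-dimethoxy-2-(2-methoxyphenyl)-4H-chromen-4-one | COc1ccccc1-c1oc2c(OC)c(OC)cc(O)c2c(=O)c1O
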